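**Retrosynthetic overview**

1. Euchrestaflavanone A ⇐ its tris-MOM ether (last step: acid removal of three MOM groups; both prenyl groups are carried through from the start).
2. Ring C ⇐ C3–C4 bond: enantioselective rhodium-catalysed intramolecular hydroacylation of an achiral 2-[(1-arylvinyl)oxy]benzaldehyde, which in one step gives ring C, the C4 ketone and the only stereocentre (C2).
3. Enabling feature: C3 is an unsubstituted CH2 between the C4 carbonyl (bonded to C4a of ring A, ortho to O1 on C8a) and C2, which carries O1, ring B and one H. C2=C3 can therefore be the alkene of an aryl α-styrenyl ether on O1 and C4 a formyl group, so ring C is their H–C(=O) adduct.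
4. Enol ether ⇐ aryl benzoate by titanium methylenation (CHO masked as its dimethyl acetal); ester ⇐ phenol-aldehyde (ring A: 2,4,6-trihydroxybenzaldehyde, C-prenylation, bis-MOM) + benzoic acid (ring B: 4-bromophenol, ortho-prenylation, MOM, Li/CO2).
5. Order of ring formation: rings A and B are bought as arenes; ring C is the only ring made, in step 9.

Key step: step 9

Abbreviations: prenyl = 3-methylbut-2-en-1-yl; MOM = methoxymethyl.

Assumption: which antipode of DTBM-SEGPHOS leads to the 2S ketone cannot be derived safely from the carbon-tethered model reactions, so the one that a first run shows to give it is meant, both being equally available.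

**Route**

Step 1
Reactants: 1 2,4,6-trihydroxybenzaldehyde; 2 prenyl bromide (1-bromo-3-methylbut-2-ene)
Product: 3 2,4,6-trihydroxy-3-prenylbenzaldehyde
Conditions: 2 (0.9 equiv), KOH (10% aq), 0 °C → rt; then AcOH to pH 5
Reagents that add atoms: none
Why: C-alkylation of the ambident phloroglucinol phenoxide by the primary allylic bromide in water, where hydrogen bonding to the phenoxide oxygens steers attack to ring carbon, and since the two open ring carbons of 1 are equivalent a single mono-C-prenyl product is expected when 2 is kept limiting.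

Step 2
Reactants: 3 2,4,6-trihydroxy-3-prenylbenzaldehyde
Product: 4 2-hydroxy-4,6-bis(methoxymethoxy)-3-prenylbenzaldehyde
Conditions: MOMCl (2.1 equiv), K2CO3, acetone, 0 °C → rt
Reagents that add atoms: chloromethyl methyl ether (MOMCl), COCCl
Why: MOM protection by O-alkylation of the phenoxides with the α-chloro ether, in which the non-chelated 4-OH and the unhindered 6-OH should react while the 2-OH, flanked by the prenyl group and hydrogen-bonded to the formyl oxygen, should stay free.

Step 3
Reactants: 5 4-bromophenol; 2 prenyl bromide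
Product: 6 4-bromo-2-prenylphenol
Conditions: NaH, toluene, rt; then 2, rt → 40 °C
Reagents that add atoms: none
Why: ortho-C-alkylation of a sodium phenoxide held as a contact ion pair in a non-polar solvent, a classical route to ortho-prenylphenols, with the para position blocked by bromine.

Step 4
Reactants: 6 4-bromo-2-prenylphenol
Product: 7 4-bromo-1-(methoxymethoxy)-2-prenylbenzene
Conditions: NaH, DMF, 0 °C; MOMCl, 0 °C → rt
Reagents that add atoms: chloromethyl methyl ether (MOMCl), COCCl
Why: Williamson-type MOM protection of the single phenol, needed so that the arene tolerates the organolithium of step 5.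

Step 5
Reactants: 7 4-bromo-1-(methoxymethoxy)-2-prenylbenzene
Product: 9 4-(methoxymethoxy)-3-prenylbenzoic acid, via aryllithium 8 (not isolated)
Conditions: n-BuLi, THF, −78 °C; CO2 (g), −78 °C → rt; cold 1 M HCl to pH 4
Reagents that add atoms: carbon dioxide, O=C=O
Why: bromine–lithium exchange, which at −78 °C should outrun deprotonation next to the MOM ether or at the allylic CH2, followed by carboxylation of the aryllithium.

Step 6
Reactants: 4 2-hydroxy-4,6-bis(methoxymethoxy)-3-prenylbenzaldehyde; 9 4-(methoxymethoxy)-3-prenylbenzoic acid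
Product: 10 2-formyl-3,5-bis(methoxymethoxy)-6-prenylphenyl 4-(methoxymethoxy)-3-prenylbenzoate
Conditions: DCC, DMAP, CH2Cl2, 0 °C → rt
Reagents that add atoms: none
Why: Steglich esterification, in which carbodiimide activation with DMAP as acyl-transfer catalyst should acylate the only free hydroxyl of 4 under neutral conditions that spare the MOM ethers.

Step 7
Reactants: 10 2-formyl-3,5-bis(methoxymethoxy)-6-prenylphenyl 4-(methoxymethoxy)-3-prenylbenzoate
Product: 11 2-(dimethoxymethyl)-3,5-bis(methoxymethoxy)-6-prenylphenyl 4-(methoxymethoxy)-3-prenylbenzoate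
Conditions: HC(OMe)3, MeOH, PPTS (cat.), rt; Et3N quench
Reagents that add atoms: trimethyl orthoformate, COC(OC)OC; methanol, CO
Why: acid-catalysed acetalisation with the orthoformate as water scavenger masks the aldehyde, which would otherwise be methylenated faster than the ester in step 8.

Step 8
Reactants: 11 2-(dimethoxymethyl)-3,5-bis(methoxymethoxy)-6-prenylphenyl 4-(methoxymethoxy)-3-prenylbenzoate
Product: 13 2-({1-[4-(methoxymethoxy)-3-prenylphenyl]ethenyl}oxy)-4,6-bis(methoxymethoxy)-3-prenylbenzaldehyde, via enol ether acetal 12 (not isolated)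
Conditions: Cp2TiMe2 (3 equiv), toluene–THF, 65 °C, dark; filtration through basic alumina; then PPTS (cat.), acetone–H2O, 0 °C; Et3N quench
Reagents that add atoms: dimethyltitanocene (Cp2TiMe2), [CH3-].[CH3-].[Ti+4].c1cc[cH-]c1.c1cc[cH-]c1; water, O
Why: Petasis methylenation turns the aryl benzoate into the α-aryloxystyrene (a standard substrate class for titanium carbonyl methylenation), and the acetal of the 2,4,6-trioxygenated benzaldehyde should then hydrolyse orders of magnitude faster than the aryl enol ether is protonated.

Step 9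
Reactants: 13 2-({1-[4-(methoxymethoxy)-3-prenylphenyl]ethenyl}oxy)-4,6-bis(methoxymethoxy)-3-prenylbenzaldehyde
Product: 14 (2S)-5,7-bis(methoxymethoxy)-2-[4-(methoxymethoxy)-3-prenylphenyl]-8-prenyl-2,3-dihydro-4H-chromen-4-one
Conditions: [Rh(cod)Cl]2 (2.5 mol %), DTBM-SEGPHOS (5.5 mol %, antipode chosen for (2S)-14), NaB[3,5-(CF3)2C6H3]4 (5 mol %), degassed 1,4-dioxane, 60 °C, argon
Reagents that add atoms: none
Why: Proposed new method: the cationic monovalent rhodium–bisphosphine complex should insert into the formyl C–H bond of 13 to give an acyl hydride of trivalent rhodium, the tethered 1,1-disubstituted enol ether then inserts into Rh–H with hydrogen going to the carbon that carries the ring-A oxygen and ring B (the future C2) and rhodium to the terminal CH2, and C–C reductive elimination from the seven-membered acyl(alkyl)rhodacycle forms the CH2–C(=O) bond (C3–C4). The closest known reaction type is the rhodium/bisphosphine-catalysed enantioselective endo-hydroacylation of ortho-allylbenzaldehydes with a 2-substituted allyl group (to 3-substituted 3,4-dihydronaphthalen-1(2H)-ones), of 2-(1-arylvinyl)benzaldehydes and of 4-substituted pent-4-enals; 13 is the oxygen-tethered analogue, and an aryl enol ether has not been shown as the alkene partner. Ring C closes in the 6-endo-trig mode, with both alkene carbons ending up in the ring. The only new stereocentre, C2, is created when hydride is delivered to one enantiotopic face of the prochiral alkene carbon, and the face is chosen by the axially chiral bisphosphine (catalyst control, no substrate stereocentre present). The step needs endo over 5-exo regioselectivity, which the 1,1-disubstitution should secure because the exo path requires a tertiary α-aryloxybenzyl–rhodium bond and reductive elimination to a quaternary centre, whereas hydride insertion is reversible and the primary alkyl eliminates readily. It also needs chemoselectivity over decarbonylation and β-aryloxide elimination, which the bulky chelating bisphosphine, the fast intramolecular alkene capture and the ring constraint of the rhodacycle are expected to provide, while the two trisubstituted prenyl alkenes are too hindered and too remote to compete.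

Step 10
Reactants: 14 (2S)-5,7-bis(methoxymethoxy)-2-[4-(methoxymethoxy)-3-prenylphenyl]-8-prenyl-2,3-dihydro-4H-chromen-4-one
Product: 15 euchrestaflavanone A, (2S)-5,7-dihydroxy-2-(4-hydroxy-3-prenylphenyl)-8-prenyl-2,3-dihydro-4H-chromen-4-one
Conditions: HCl (3 M aq), MeOH, 50 °C, short reaction time
Reagents that add atoms: none
Why: acid-catalysed transacetalisation of the three MOM ethers to methanol, under which the S centre should be retained because C2 is not enolisable and ring opening to the chalcone is a base-mediated process, while the short mild exposure limits acid cyclisation of the ortho-prenylphenols.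

**Compound list**

1 | 2,4,6-trihydroxybenzaldehyde | O=Cc1c(O)cc(O)cc1O | starting material
2 | prenyl bromide (1-bromo-3-methylbut-2-ene) | CC(C)=CCBr | starting material
3 | 2,4,6-trihydroxy-3-prenylbenzaldehyde | CC(C)=CCc1c(O)cc(O)c(C=O)c1O | intermediate
4 | 2-hydroxy-4,6-bis(methoxymethoxy)-3-prenylbenzaldehyde | CC(C)=CCc1c(OCOC)cc(OCOC)c(C=O)c1O | intermediate
5 | 4-bromophenol | Oc1ccc(Br)cc1 | starting material
6 | 4-bromo-2-prenylphenol | CC(C)=CCc1cc(Br)ccc1O | intermediate
7 | 4-bromo-1-(methoxymethoxy)-2-prenylbenzene | CC(C)=CCc1cc(Br)ccc1OCOC | intermediate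
8 | [4-(methoxymethoxy)-3-prenylphenyl]lithium (formed in the flask) | [Li]c1ccc(OCOC)c(CC=C(C)C)c1 | intermediate
9 | 4-(methoxymethoxy)-3-prenylbenzoic acid | CC(C)=CCc1cc(C(=O)O)ccc1OCOC | intermediate
10 | 2-formyl-3,5-bis(methoxymethoxy)-6-prenylphenyl 4-(methoxymethoxy)-3-prenylbenzoate | CC(C)=CCc1cc(C(=O)Oc2c(CC=C(C)C)c(OCOC)cc(OCOC)c2C=O)ccc1OCOC | intermediate
11 | 2-(dimethoxymethyl)-3,5-bis(methoxymethoxy)-6-prenylphenyl 4-(methoxymethoxy)-3-prenylbenzoate | CC(C)=CCc1cc(C(=O)Oc2c(CC=C(C)C)c(OCOC)cc(OCOC)c2C(OC)OC)ccc1OCOC | intermediate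
12 | 2-(dimethoxymethyl)-3,5-bis(methoxymethoxy)-6-prenylphenyl 1-[4-(methoxymethoxy)-3-prenylphenyl]ethenyl ether (formed in the flask) | CC(C)=CCc1cc(C(=C)Oc2c(CC=C(C)C)c(OCOC)cc(OCOC)c2C(OC)OC)ccc1OCOC | intermediate
13 | 2-({1-[4-(methoxymethoxy)-3-prenylphenyl]ethenyl}oxy)-4,6-bis(methoxymethoxy)-3-prenylbenzaldehyde | CC(C)=CCc1cc(C(=C)Oc2c(CC=C(C)C)c(OCOC)cc(OCOC)c2C=O)ccc1OCOC | intermediate
14 | (2S)-5,7-bis(methoxymethoxy)-2-[4-(methoxymethoxy)-3-prenylphenyl]-8-prenyl-2,3-dihydro-4H-chromen-4-one | CC(C)=CCc1cc([C@@H]2CC(=O)c3c(OCOC)cc(OCOC)c(CC=C(C)C)c3O2)ccc1OCOC | intermediate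
15 | euchrestaflavanone A, (2S)-5,7-dihydroxy-2-(4-hydroxy-3-prenylphenyl)-8-prenyl-2,3-dihydro-4H-chromen-4-one | CC(C)=CCc1cc([C@@H]2CC(=O)c3c(O)cc(O)c(CC=C(C)C)c3O2)ccc1O | target

**Step count and risks**

Total step count: 10 (steps 1–2 for the ring-A fragment, steps 3–5 for the ring-B fragment, steps 6–10 after their union).

Longest linear sequence: 8 steps (steps 3, 4, 5, 6, 7, 8, 9, 10, from 4-bromophenol 5 to 15).

Steps most likely to fail:

1. Step 9 (proposed new method). The hydride may insert in the opposite sense and lead to exo closure, the acyl hydride may decarbonylate, the alkylrhodium may undergo β-aryloxide elimination, or the catalyst may discriminate the alkene faces poorly. The fallback uses known chemistry, forms the same ring bond and sets the stereocentre before ring closure; it sets out from 7 and 4 and comes back at 14. Aryllithium 8, generated from 7 as in step 5, is acylated with the commercial Weinreb amide 2-[(tert-butyldimethylsilyl)oxy]-N-methoxy-N-methylacetamide (THF, −78 °C) to give 2-[(tert-butyldimethylsilyl)oxy]-1-[4-(methoxymethoxy)-3-prenylphenyl]ethan-1-one F1. Noyori transfer hydrogenation (RuCl[(R,R)-TsDPEN](p-cymene), HCO2H–Et3N, rt, prenyl alkene inert) should give (1S)-2-[(tert-butyldimethylsilyl)oxy]-1-[4-(methoxymethoxy)-3-prenylphenyl]ethan-1-ol F2. Mitsunobu etherification of phenol 4 (PPh3, DIAD, toluene, 0 °C) with inversion should give 2-{(1R)-2-[(tert-butyldimethylsilyl)oxy]-1-[4-(methoxymethoxy)-3-prenylphenyl]ethoxy}-4,6-bis(methoxymethoxy)-3-prenylbenzaldehyde F3. Bu4NF/AcOH (THF, 0 °C) should free 2-{(1R)-2-hydroxy-1-[4-(methoxymethoxy)-3-prenylphenyl]ethoxy}-4,6-bis(methoxymethoxy)-3-prenylbenzaldehyde F4, and TsCl, Et3N, DMAP (CH2Cl2) should give (2R)-2-[2-formyl-3,5-bis(methoxymethoxy)-6-prenylphenoxy]-2-[4-(methoxymethoxy)-3-prenylphenyl]ethyl 4-methylbenzenesulfonate F5. A carbene-catalysed intramolecular nucleophilic substitution (3-benzyl-5-(2-hydroxyethyl)-4-methylthiazolium chloride, DBU, THF or xylene, heat), the known route from 2-(2-sulfonyloxyethoxy)benzaldehydes to chroman-4-ones, then lets the Breslow intermediate of the formyl group displace the primary tosylate and closes ring C to 14 without touching the C2 centre.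

2. Step 8. Methylenation of the doubly ortho-substituted aryl ester may be sluggish, or the aryl enol ether may be protonated and hydrolysed while the acetal is opened. The fallback builds the enol ether C–O bond by cross-coupling, so no aldehyde masking is needed; it sets out from 7 and 4 and comes back at 13. Aryllithium 8 (from 7, n-BuLi, THF, −78 °C) is acylated with N-methoxy-N-methylacetamide to give 1-[4-(methoxymethoxy)-3-prenylphenyl]ethan-1-one F6. Kinetic enolisation and triflation (KN(SiMe3)2, PhNTf2, THF, −78 °C) should give 1-[4-(methoxymethoxy)-3-prenylphenyl]ethenyl trifluoromethanesulfonate F7. Palladium-catalysed C–O coupling of this enol triflate with phenol 4 (Pd2(dba)3, 2-(di-tert-butylphosphino)biphenyl, K3PO4, toluene, 80 °C) should then give 13 directly.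

3. Step 1. The ambident phloroglucinol anion may undergo O-alkylation and double C-alkylation, and in step 2 the wrong ortho hydroxyl may be protected. The fallback delivers the ortho-prenyl group by aromatic Claisen rearrangement of a 1,1-dimethylallyl ether; it sets out from 1 and comes back at 4. MOMCl (2.1 equiv) and K2CO3 in acetone should give 2-hydroxy-4,6-bis(methoxymethoxy)benzaldehyde F8. O-Alkylation with 3-chloro-3-methylbut-1-yne (DBU, CuCl2 cat., MeCN, 0 °C) should give 2,4-bis(methoxymethoxy)-6-[(2-methylbut-3-yn-2-yl)oxy]benzaldehyde F9. Semihydrogenation (H2, Pd/CaCO3 poisoned with Pb(OAc)2, quinoline, EtOAc) should give 2,4-bis(methoxymethoxy)-6-[(2-methylbut-3-en-2-yl)oxy]benzaldehyde F10. Heating in toluene (100 °C) should bring about the [3,3] shift to the only free ortho carbon with allyl inversion, and rearomatisation then gives 4 with the free hydroxyl next to the prenyl group by construction.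

**Further compounds**

F1 | step 9 | 2-[(tert-butyldimethylsilyl)oxy]-1-[4-(methoxymethoxy)-3-prenylphenyl]ethan-1-one | CC(C)=CCc1cc(C(=O)CO[Si](C)(C)C(C)(C)C)ccc1OCOC
F2 | step 9 | (1S)-2-[(tert-butyldimethylsilyl)oxy]-1-[4-(methoxymethoxy)-3-prenylphenyl]ethan-1-ol | CC(C)=CCc1cc([C@H](O)CO[Si](C)(C)C(C)(C)C)ccc1OCOC
F3 | step 9 | 2-{(1R)-2-[(tert-butyldimethylsilyl)oxy]-1-[4-(methoxymethoxy)-3-prenylphenyl]ethoxy}-4,6-bis(methoxymethoxy)-3-prenylbenzaldehyde | CC(C)=CCc1cc([C@@H](Oc2c(CC=C(C)C)c(OCOC)cc(OCOC)c2C=O)CO[Si](C)(C)C(C)(C)C)ccc1OCOC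
F4 | step 9 | 2-{(1R)-2-hydroxy-1-[4-(methoxymethoxy)-3-prenylphenyl]ethoxy}-4,6-bis(methoxymethoxy)-3-prenylbenzaldehyde | CC(C)=CCc1cc([C@@H](Oc2c(CC=C(C)C)c(OCOC)cc(OCOC)c2C=O)CO)ccc1OCOC
F5 | step 9 | (2R)-2-[2-formyl-3,5-bis(methoxymethoxy)-6-prenylphenoxy]-2-[4-(methoxymethoxy)-3-prenylphenyl]ethyl 4-methylbenzenesulfonate | CC(C)=CCc1cc([C@@H](Oc2c(CC=C(C)C)c(OCOC)cc(OCOC)c2C=O)COS(=O)(=O)c2ccc(C)cc2)ccc1OCOC
F6 | step 8 | 1-[4-(methoxymethoxy)-3-prenylphenyl]ethan-1-one | CC(C)=CCc1cc(C(C)=O)ccc1OCOC
F7 | step 8 | 1-[4-(methoxymethoxy)-3-prenylphenyl]ethenyl trifluoromethanesulfonate | CC(C)=CCc1cc(C(=C)OS(=O)(=O)C(F)(F)F)ccc1OCOC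
F8 | step 1 | 2-hydroxy-4,6-bis(methoxymethoxy)benzaldehyde | O=Cc1c(O)cc(OCOC)cc1OCOC
F9 | step 1 | 2,4-bis(methoxymethoxy)-6-[(2-methylbut-3-yn-2-yl)oxy]benzaldehyde | C#CC(C)(C)Oc1cc(OCOC)cc(OCOC)c1C=O
F10 | step 1 | 2,4-bis(methoxymethoxy)-6-[(2-methylbut-3-en-2-yl)oxy]benzaldehyde | C=CC(C)(C)Oc1cc(OCOC)cc(OCOC)c1C=O
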